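**Retrosynthetic overview**

1. Gemichalcone A (21) ⇐ fluoride desilylation of 20 ⇐ late aromatisation of ring A: sulfoxide syn-elimination and tautomerisation of the sulfenylated cyclohexane-1,3-dione 18.
2. 18 ⇐ union of the two halves at the bond from ring carbon C3' to the allylic CH2 of the C5 chain: palladium-catalysed allylation of C2 of dione 17 by the (Z)-allylic carbonate 10, which already carries the feruloyl ester.
3. Enabling feature: C3' of ring A lies between the two oxygen-bearing carbons C2' and C4'. At the dihydro oxidation level it is therefore C2 of a cyclohexane-1,3-dione, the only soft carbon nucleophile of that fragment; the acyl-bearing carbon C1' (dione C4) carries a phenylsulfanyl group that blocks it and later delivers the C5'=C6' unsaturation.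
4. 17 ⇐ 3-ethoxycyclohex-2-enone 13 by C6-acylation with silylated p-coumaroyl chloride, sulfenylation and hydrolysis; 10 ⇐ Still–Gennari (Z)-enoate 3 by reduction, acylation with silylated feruloyl chloride, selective desilylation and carbonate formation.
5. Ring order: ring B and the feruloyl arene are bought as cinnamic acids; ring A is bought as the carbocycle of 13, carried non-aromatic through the route and aromatised last (step 12).

Key step: step 11

Remark: the side-chain alkene is taken as Z (CH2O cis to CH2–aryl), as the SMILES encodes. Compounds 15 to 19 are racemic or enol/diastereomer mixtures; their temporary stereocentres vanish in step 12.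

**Route**

Step 1
Reactants: 1 (tert-butyldimethylsilyloxy)acetaldehyde; 2 ethyl 2-[bis(2,2,2-trifluoroethoxy)phosphoryl]propanoate
Product: 3 ethyl (Z)-4-[(tert-butyldimethylsilyl)oxy]-2-methylbut-2-enoate
Conditions: KN(SiMe3)2, 18-crown-6, THF, −78 °C
Reagents that add atoms: none
Why: Still–Gennari olefination, in which the electron-poor phosphonate with a dissociated potassium counter-ion eliminates from the kinetic adduct, so the trisubstituted enoate should form with the ester cis to CH2OSi (Z).

Step 2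
Reactants: 3 ethyl (Z)-4-[(tert-butyldimethylsilyl)oxy]-2-methylbut-2-enoate
Product: 4 (Z)-4-[(tert-butyldimethylsilyl)oxy]-2-methylbut-2-en-1-ol
Conditions: i-Bu2AlH (2.5 equiv), CH2Cl2, −78 °C → 0 °C; aqueous work-up
Reagents that add atoms: none
Why: Hydride reduction of an α,β-unsaturated ester to the allylic alcohol at low temperature is reliable and should leave the silyl ether and the Z geometry untouched.

Step 3
Reactants: 5 (E)-ferulic acid
Product: 6 tert-butyldimethylsilyl (E)-3-{4-[(tert-butyldimethylsilyl)oxy]-3-methoxyphenyl}acrylate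
Conditions: t-BuMe2SiCl (2.2 equiv), imidazole, DMF, rt
Reagents that add atoms: tert-butyl(chloro)dimethylsilane, CC(C)(C)[Si](C)(C)Cl
Why: Standard silylation of phenol and carboxylic acid with a silyl chloride and imidazole, the silyl ester serving as the acid chloride precursor for step 4.

Step 4
Reactants: 6 tert-butyldimethylsilyl (E)-3-{4-[(tert-butyldimethylsilyl)oxy]-3-methoxyphenyl}acrylate; 4 (Z)-4-[(tert-butyldimethylsilyl)oxy]-2-methylbut-2-en-1-ol
Product: 8 (Z)-4-[(tert-butyldimethylsilyl)oxy]-2-methylbut-2-en-1-yl (E)-3-{4-[(tert-butyldimethylsilyl)oxy]-3-methoxyphenyl}acrylate, via acid chloride 7 (not isolated)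
Conditions: (COCl)2, DMF (cat.), CH2Cl2, 0 °C → rt, evaporate; then 4, pyridine, 4-(dimethylamino)pyridine (cat.), CH2Cl2, 0 °C
Reagents that add atoms: none
Why: Oxalyl chloride with catalytic DMF converts tert-butyldimethylsilyl esters directly into acid chlorides under neutral conditions, and acylation of the primary allylic alcohol then gives the ester without touching either double-bond geometry.

Step 5
Reactants: 8 (Z)-4-[(tert-butyldimethylsilyl)oxy]-2-methylbut-2-en-1-yl (E)-3-{4-[(tert-butyldimethylsilyl)oxy]-3-methoxyphenyl}acrylate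
Product: 9 (Z)-4-hydroxy-2-methylbut-2-en-1-yl (E)-3-{4-[(tert-butyldimethylsilyl)oxy]-3-methoxyphenyl}acrylate
Conditions: camphor-10-sulfonic acid (0.1 equiv), MeOH/CH2Cl2 (1:1), 0 °C
Reagents that add atoms: none
Why: Acid-catalysed methanolysis cleaves a primary alkyl silyl ether much faster than an aryl silyl ether, and at 0 °C neither transesterification nor acyl shift to the freed cis-hydroxymethyl group should compete.

Step 6
Reactants: 9 (Z)-4-hydroxy-2-methylbut-2-en-1-yl (E)-3-{4-[(tert-butyldimethylsilyl)oxy]-3-methoxyphenyl}acrylate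
Product: 10 (Z)-4-[(methoxycarbonyl)oxy]-2-methylbut-2-en-1-yl (E)-3-{4-[(tert-butyldimethylsilyl)oxy]-3-methoxyphenyl}acrylate
Conditions: ClCO2Me, pyridine, CH2Cl2, 0 °C
Reagents that add atoms: methyl chloroformate, COC(=O)Cl
Why: Routine carbonate formation on a primary allylic alcohol installs the leaving group that ionises with zerovalent palladium under neutral conditions.

Step 7
Reactants: 11 (E)-4-hydroxycinnamic acid (p-coumaric acid)
Product: 12 tert-butyldimethylsilyl (E)-3-{4-[(tert-butyldimethylsilyl)oxy]phenyl}acrylate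
Conditions: t-BuMe2SiCl (2.2 equiv), imidazole, DMF, rt
Reagents that add atoms: tert-butyl(chloro)dimethylsilane, CC(C)(C)[Si](C)(C)Cl
Why: Same silylation as in step 3, giving the protected phenol and the silyl ester needed for neutral acid chloride formation.

Step 8
Reactants: 12 tert-butyldimethylsilyl (E)-3-{4-[(tert-butyldimethylsilyl)oxy]phenyl}acrylate; 13 3-ethoxycyclohex-2-en-1-one
Product: 15 6-[(E)-3-{4-[(tert-butyldimethylsilyl)oxy]phenyl}acryloyl]-3-ethoxycyclohex-2-en-1-one, via acid chloride 14 (not isolated)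
Conditions: (COCl)2, DMF (cat.), CH2Cl2, 0 °C → rt, evaporate; 13 (2.0 equiv), LiN(SiMe3)2 (2.0 equiv), THF, −78 °C, then 14; aq. NH4Cl
Reagents that add atoms: none
Why: Kinetic deprotonation of the vinylogous ester occurs at C6 (Stork–Danheiser enolate), and Claisen-type C-acylation by the acid chloride, with the second equivalent of enolate absorbing the acidic β-diketone proton, should give the 6-acyl enone.

Step 9
Reactants: 15 6-[(E)-3-{4-[(tert-butyldimethylsilyl)oxy]phenyl}acryloyl]-3-ethoxycyclohex-2-en-1-one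
Product: 16 6-[(E)-3-{4-[(tert-butyldimethylsilyl)oxy]phenyl}acryloyl]-3-ethoxy-6-(phenylsulfanyl)cyclohex-2-en-1-one
Conditions: N-(phenylsulfanyl)phthalimide, Et3N (cat.), CH2Cl2, 0 °C → rt
Reagents that add atoms: N-(phenylsulfanyl)phthalimide, O=C1N(Sc2ccccc2)C(=O)c2ccccc12
Why: Amine-catalysed α-sulfenylation of a β-diketone at its doubly activated carbon is a standard soft electrophilic substitution; it makes C6 quaternary, which blocks this carbon in the key step and stores the later ring unsaturation.

Step 10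
Reactants: 16 6-[(E)-3-{4-[(tert-butyldimethylsilyl)oxy]phenyl}acryloyl]-3-ethoxy-6-(phenylsulfanyl)cyclohex-2-en-1-one
Product: 17 4-[(E)-3-{4-[(tert-butyldimethylsilyl)oxy]phenyl}acryloyl]-4-(phenylsulfanyl)cyclohexane-1,3-dione
Conditions: 1 M HCl (aq.), THF, rt
Reagents that add atoms: water, O
Why: Dilute aqueous acid hydrolyses the β-alkoxy enone (vinylogous ester) to the cyclohexane-1,3-dione at room temperature, conditions the aryl silyl ether, the thioether and the non-enolisable β-diketone should survive.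

Step 11
Reactants: 17 4-[(E)-3-{4-[(tert-butyldimethylsilyl)oxy]phenyl}acryloyl]-4-(phenylsulfanyl)cyclohexane-1,3-dione; 10 (Z)-4-[(methoxycarbonyl)oxy]-2-methylbut-2-en-1-yl (E)-3-{4-[(tert-butyldimethylsilyl)oxy]-3-methoxyphenyl}acrylate
Product: 18 (Z)-4-{3-[(E)-3-{4-[(tert-butyldimethylsilyl)oxy]phenyl}acryloyl]-2,6-dioxo-3-(phenylsulfanyl)cyclohexyl}-2-methylbut-2-en-1-yl (E)-3-{4-[(tert-butyldimethylsilyl)oxy]-3-methoxyphenyl}acrylate
Conditions: Pd(PPh3)4 (5 mol %), 17 (1.1 equiv), THF, 0 °C → rt
Reagents that add atoms: none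
Why: Zerovalent palladium ionises the allylic methyl carbonate of 10 with loss of CO2, the methoxide released deprotonates the cyclic 1,3-dione 17 (pKa about 5), and the soft enolate attacks the unsubstituted CH2 terminus of the allylpalladium cation from the face opposite the metal, forming the bond between dione C2 (the future C3' of ring A) and the allylic CH2. The closest known reaction type is the Tsuji–Trost C-allylation of cyclohexane-1,3-diones with allylic carbonates under neutral conditions; no ring is closed, and the only new stereocentre (C2) is enolisable and is erased together with C4 on aromatisation, so no stereocontrol is needed. Site selectivity is secured by the substrate: C2 is the only carbon acid because C4 is quaternary through the phenylsulfanyl group, and O-allyl enol ethers formed reversibly are re-ionised by the catalyst and drain to the C-allyl product. Attack at the less hindered allyl terminus gives the linear chain, and the carbonate should react in preference to the allylic cinnamate ester because carbonates ionise much faster and irreversibly, helped by low temperature and a slight excess of 17 that also suppresses double allylation. The Z geometry should survive because syn–anti exchange at the disubstituted allyl terminus would require a tertiary sigma-allyl palladium species, as in the known retention of geometry with neryl-type substrates.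

Step 12
Reactants: 18 (Z)-4-{3-[(E)-3-{4-[(tert-butyldimethylsilyl)oxy]phenyl}acryloyl]-2,6-dioxo-3-(phenylsulfanyl)cyclohexyl}-2-methylbut-2-en-1-yl (E)-3-{4-[(tert-butyldimethylsilyl)oxy]-3-methoxyphenyl}acrylate
Product: 20 (Z)-4-{3-[(E)-3-{4-[(tert-butyldimethylsilyl)oxy]phenyl}acryloyl]-2,6-dihydroxyphenyl}-2-methylbut-2-en-1-yl (E)-3-{4-[(tert-butyldimethylsilyl)oxy]-3-methoxyphenyl}acrylate, via sulfoxide 19 (not isolated)
Conditions: 3-chloroperbenzoic acid (1.0 equiv), CH2Cl2, −78 °C → −20 °C; then warm to 40 °C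
Reagents that add atoms: none
Why: Sulfide oxidation at low temperature is far faster than alkene epoxidation, and the resulting α-sulfinyl β-diketone can undergo thermal syn-elimination only toward C5 (Trost sulfenylation–dehydrosulfenylation), giving a cyclohex-4-ene-1,3-dione that is the keto tautomer of the resorcinol and should aromatise spontaneously to ring A.

Step 13
Reactants: 20 (Z)-4-{3-[(E)-3-{4-[(tert-butyldimethylsilyl)oxy]phenyl}acryloyl]-2,6-dihydroxyphenyl}-2-methylbut-2-en-1-yl (E)-3-{4-[(tert-butyldimethylsilyl)oxy]-3-methoxyphenyl}acrylate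
Product: 21 gemichalcone A
Conditions: Bu4NF (2.2 equiv), AcOH (2.5 equiv), THF, 0 °C
Reagents that add atoms: none
Why: Acetic acid-buffered fluoride cleaves aryl silyl ethers rapidly at 0 °C, and the buffered medium should prevent cleavage of the allylic ester and base-induced chalcone–flavanone cyclisation.

**Compound list**

1 | (tert-butyldimethylsilyloxy)acetaldehyde | O=CCO[Si](C)(C)C(C)(C)C | starting material
2 | ethyl 2-[bis(2,2,2-trifluoroethoxy)phosphoryl]propanoate | CCOC(=O)C(C)P(=O)(OCC(F)(F)F)OCC(F)(F)F | starting material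
3 | ethyl (Z)-4-[(tert-butyldimethylsilyl)oxy]-2-methylbut-2-enoate | CCOC(=O)/C(C)=C\CO[Si](C)(C)C(C)(C)C | intermediate
4 | (Z)-4-[(tert-butyldimethylsilyl)oxy]-2-methylbut-2-en-1-ol | OC/C(C)=C\CO[Si](C)(C)C(C)(C)C | intermediate
5 | (E)-ferulic acid | COc1cc(/C=C/C(=O)O)ccc1O | starting material
6 | tert-butyldimethylsilyl (E)-3-{4-[(tert-butyldimethylsilyl)oxy]-3-methoxyphenyl}acrylate | COc1cc(/C=C/C(=O)O[Si](C)(C)C(C)(C)C)ccc1O[Si](C)(C)C(C)(C)C | intermediate
7 | (E)-3-{4-[(tert-butyldimethylsilyl)oxy]-3-methoxyphenyl}acryloyl chloride (not isolated) | COc1cc(/C=C/C(Cl)=O)ccc1O[Si](C)(C)C(C)(C)C | intermediate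
8 | (Z)-4-[(tert-butyldimethylsilyl)oxy]-2-methylbut-2-en-1-yl (E)-3-{4-[(tert-butyldimethylsilyl)oxy]-3-methoxyphenyl}acrylate | COc1cc(/C=C/C(=O)OC/C(C)=C\CO[Si](C)(C)C(C)(C)C)ccc1O[Si](C)(C)C(C)(C)C | intermediate
9 | (Z)-4-hydroxy-2-methylbut-2-en-1-yl (E)-3-{4-[(tert-butyldimethylsilyl)oxy]-3-methoxyphenyl}acrylate | COc1cc(/C=C/C(=O)OC/C(C)=C\CO)ccc1O[Si](C)(C)C(C)(C)C | intermediate
10 | (Z)-4-[(methoxycarbonyl)oxy]-2-methylbut-2-en-1-yl (E)-3-{4-[(tert-butyldimethylsilyl)oxy]-3-methoxyphenyl}acrylate | COc1cc(/C=C/C(=O)OC/C(C)=C\COC(=O)OC)ccc1O[Si](C)(C)C(C)(C)C | intermediate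
11 | (E)-4-hydroxycinnamic acid (p-coumaric acid) | OC(=O)/C=C/c1ccc(O)cc1 | starting material
12 | tert-butyldimethylsilyl (E)-3-{4-[(tert-butyldimethylsilyl)oxy]phenyl}acrylate | CC(C)(C)[Si](C)(C)OC(=O)/C=C/c1ccc(O[Si](C)(C)C(C)(C)C)cc1 | intermediate
13 | 3-ethoxycyclohex-2-en-1-one | CCOC1=CC(=O)CCC1 | starting material
14 | (E)-3-{4-[(tert-butyldimethylsilyl)oxy]phenyl}acryloyl chloride (not isolated) | O=C(Cl)/C=C/c1ccc(O[Si](C)(C)C(C)(C)C)cc1 | intermediate
15 | 6-[(E)-3-{4-[(tert-butyldimethylsilyl)oxy]phenyl}acryloyl]-3-ethoxycyclohex-2-en-1-one (racemic, enolised β-diketone) | CCOC1=CC(=O)C(C(=O)/C=C/c2ccc(O[Si](C)(C)C(C)(C)C)cc2)CC1 | intermediate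
16 | 6-[(E)-3-{4-[(tert-butyldimethylsilyl)oxy]phenyl}acryloyl]-3-ethoxy-6-(phenylsulfanyl)cyclohex-2-en-1-one (racemic) | CCOC1=CC(=O)C(Sc2ccccc2)(C(=O)/C=C/c2ccc(O[Si](C)(C)C(C)(C)C)cc2)CC1 | intermediate
17 | 4-[(E)-3-{4-[(tert-butyldimethylsilyl)oxy]phenyl}acryloyl]-4-(phenylsulfanyl)cyclohexane-1,3-dione (racemic, drawn as diketone) | O=C1CC(=O)C(Sc2ccccc2)(C(=O)/C=C/c2ccc(O[Si](C)(C)C(C)(C)C)cc2)CC1 | intermediate
18 | (Z)-4-{3-[(E)-3-{4-[(tert-butyldimethylsilyl)oxy]phenyl}acryloyl]-2,6-dioxo-3-(phenylsulfanyl)cyclohexyl}-2-methylbut-2-en-1-yl (E)-3-{4-[(tert-butyldimethylsilyl)oxy]-3-methoxyphenyl}acrylate (diastereomer/enol mixture) | O=C1CCC(Sc2ccccc2)(C(=O)/C=C/c2ccc(O[Si](C)(C)C(C)(C)C)cc2)C(=O)C1C/C=C(C)\COC(=O)/C=C/c1ccc(O[Si](C)(C)C(C)(C)C)c(OC)c1 | intermediate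
19 | S-oxide (phenylsulfinyl analogue) of 18 (not isolated) | O=C1CCC(S(=O)c2ccccc2)(C(=O)/C=C/c2ccc(O[Si](C)(C)C(C)(C)C)cc2)C(=O)C1C/C=C(C)\COC(=O)/C=C/c1ccc(O[Si](C)(C)C(C)(C)C)c(OC)c1 | intermediate
20 | (Z)-4-{3-[(E)-3-{4-[(tert-butyldimethylsilyl)oxy]phenyl}acryloyl]-2,6-dihydroxyphenyl}-2-methylbut-2-en-1-yl (E)-3-{4-[(tert-butyldimethylsilyl)oxy]-3-methoxyphenyl}acrylate (gemichalcone A bis-silyl ether) | COc1cc(/C=C/C(=O)OC/C(C)=C\Cc2c(O)ccc(C(=O)/C=C/c3ccc(O[Si](C)(C)C(C)(C)C)cc3)c2O)ccc1O[Si](C)(C)C(C)(C)C | intermediate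
21 | gemichalcone A | COc1cc(/C=C/C(=O)OC/C(C)=C\Cc2c(O)ccc(C(=O)/C=C/c3ccc(O)cc3)c2O)ccc1O | target

**Step count and risks**

Total step count: 13.
Longest linear sequence: 8 steps (1, 2, 4, 5, 6, 11, 12, 13).

Steps most likely to fail:

Step 11. The catalyst may also ionise the allylic cinnamate ester of 10 or of the product, which would scramble or strip the chain. C2 may be allylated twice, or syn–anti isomerisation of the allylpalladium intermediate may erode the Z geometry. The fallback drops the metal and sets out from alcohol 9. Appel bromination (CBr4, PPh3, CH2Cl2, 0 °C) would give (Z)-4-bromo-2-methylbut-2-en-1-yl (E)-3-{4-[(tert-butyldimethylsilyl)oxy]-3-methoxyphenyl}acrylate F1. The potassium enolate of 17 (KHCO3) would then be alkylated with F1 in a water-rich medium (H2O/THF), the classical protocol for C-alkylation of cyclohexane-1,3-diones with allylic bromides, where hydrogen bonding to the enolate oxygens favours carbon. Direct SN2 displacement cannot touch the allylic ester and keeps the alkene geometry. The route is rejoined at 18.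

Step 12. Oxidation may occur at the wrong site (epoxidation of the trisubstituted alkene, hydroxylation of the enolised dione), or the syn-elimination may be sluggish and the sulfenic acid may add back. The fallback gives up sulfur and sets out from 15. Hydrolysis (1 M HCl, THF) would give 4-[(E)-3-{4-[(tert-butyldimethylsilyl)oxy]phenyl}acryloyl]cyclohexane-1,3-dione F2. Allylation with 10 and Pd(PPh3)4 as in step 11 would give (Z)-4-{3-[(E)-3-{4-[(tert-butyldimethylsilyl)oxy]phenyl}acryloyl]-2,6-dioxocyclohexyl}-2-methylbut-2-en-1-yl (E)-3-{4-[(tert-butyldimethylsilyl)oxy]-3-methoxyphenyl}acrylate F3. C2 selectivity then rests on the cyclic 1,3-dione being several pK units more acidic than the exocyclic β-diketone C–H. Dehydrogenation of the enolised ring with 2,3-dichloro-5,6-dicyano-1,4-benzoquinone (DDQ, 1 equiv, dioxane, rt) rejoins the route at 20.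

Step 8. The lithium enolate may be acylated on oxygen or twice, or may add in conjugate fashion to the acryloyl unit instead of undergoing C-acylation. The fallback sets out from 13 and builds the β-diketone by aldol addition and oxidation. (E)-3-{4-[(tert-butyldimethylsilyl)oxy]phenyl}prop-2-enal F4 would be made from commercial (E)-4-hydroxycinnamaldehyde with t-BuMe2SiCl and imidazole. The enolate of 13 (LiN(i-Pr)2, THF, −78 °C) would add to F4 to give 3-ethoxy-6-[(E)-1-hydroxy-3-{4-[(tert-butyldimethylsilyl)oxy]phenyl}prop-2-en-1-yl]cyclohex-2-en-1-one F5. Dess–Martin periodinane oxidation of F5 rejoins the route at 15.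

Further compounds
F1 | step 11 | (Z)-4-bromo-2-methylbut-2-en-1-yl (E)-3-{4-[(tert-butyldimethylsilyl)oxy]-3-methoxyphenyl}acrylate | COc1cc(/C=C/C(=O)OC/C(C)=C\CBr)ccc1O[Si](C)(C)C(C)(C)C
F2 | step 12 | 4-[(E)-3-{4-[(tert-butyldimethylsilyl)oxy]phenyl}acryloyl]cyclohexane-1,3-dione | O=C1CC(=O)C(C(=O)/C=C/c2ccc(O[Si](C)(C)C(C)(C)C)cc2)CC1
F3 | step 12 | (Z)-4-{3-[(E)-3-{4-[(tert-butyldimethylsilyl)oxy]phenyl}acryloyl]-2,6-dioxocyclohexyl}-2-methylbut-2-en-1-yl (E)-3-{4-[(tert-butyldimethylsilyl)oxy]-3-methoxyphenyl}acrylate | O=C1CCC(C(=O)/C=C/c2ccc(O[Si](C)(C)C(C)(C)C)cc2)C(=O)C1C/C=C(C)\COC(=O)/C=C/c1ccc(O[Si](C)(C)C(C)(C)C)c(OC)c1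
F4 | step 8 | (E)-3-{4-[(tert-butyldimethylsilyl)oxy]phenyl}prop-2-enal | O=C/C=C/c1ccc(O[Si](C)(C)C(C)(C)C)cc1
F5 | step 8 | 3-ethoxy-6-[(E)-1-hydroxy-3-{4-[(tert-butyldimethylsilyl)oxy]phenyl}prop-2-en-1-yl]cyclohex-2-en-1-one | CCOC1=CC(=O)C(C(O)/C=C/c2ccc(O[Si](C)(C)C(C)(C)C)cc2)CC1
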